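## The problem

Compound 15 is a 3-arylchromen-4-one (an isoflavone): benzo ring A is fused to pyranone ring C, and the 2,4-dihydroxyphenyl ring B sits on C3. There is no stereocenter, so the difficulty lies in connectivity and in telling four phenolic oxygens apart. O7 carries the 3-methylbut-2-enyl (prenyl) group, while O5, O2' and O4' are free. The prenyl aryl ether is the fragile group: it ionises to an allyl cation under strong Brønsted or Lewis acid, and hydrogenolysis would saturate it. That excludes the usual methyl ether and benzyl ether end games. The second weak point is C2, a vinylogous ester carbon at which hydroxide and amines add and open ring C. The enabling feature is that ring A carries a heteroatom on C5, C7 and C8a, which are the two positions ortho and the one position para to C4a, the carbon holding the C4 carbonyl. A 2,4,6-trifluorobenzoyl group can therefore stand for ring A plus C4. Its two ortho fluorines are equivalent, one is displaced by the C2-bound oxygen to close ring C, and the other two stay activated by the chromone carbonyl for replacement by oxygen nucleophiles, one after the other.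

## Retrosynthesis

**15 from 14.** The last bonds cut are the two acetal O–CH2 bonds masking O2' and O4'. Ring B must be protected through a hydride reduction, an amine condensation, an acylation and three base-mediated substitutions, and must be freed without hydrogenolysis or a strong Lewis acid. Methoxymethyl acetals meet both demands, whereas benzyl or methyl ethers would cost the prenyl group on removal. The forward reaction must cleave the acetals faster than the allylic ether ionises.

**14 from 12.** The C5–O bond is cut and the hydroxyl traced to fluorine. In 12 the C5–F bond is ortho to the C4 carbonyl and is the only leaving group left on ring A. Free hydroxide would add at C2 and destroy ring C, so the oxygen is delivered by an alkoxide that unmasks itself by β-elimination; the ether 13 is the intermediate. The forward reaction must substitute at the peri position faster than it adds at C2.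

**12 from 10 and 11.** The C7–O bond is cut, so that prenol 11 is the nucleophile and C7 the electrophile. The neighbouring cut, alkylation of a 7-phenol at O–CH2, would require that phenol to be the only free one on the molecule. With fluorine in place, no ring-A phenol ever needs protection or differentiation. Difluoride 10 is simpler by one whole substituent pattern; its two fluorines differ only in being para or ortho to the carbonyl. The forward reaction must substitute para before ortho, and only once.

**10 from 6 and 7 (key disconnection).** Three bonds of ring C are cut: C3–C4, C2–O1 and O1–C8a.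
- The cut divides the molecule into the commercial acid chloride 7, which is ring A plus C4, and the enamine 6, which is ring B plus C3 and C2.
- The classical cut at C4–C4a (acylation of a phloroglucinol) and a cross-coupling cut at C3–C1' both need the ring-A oxygens in place and already differentiated. This cut postpones them to two ordered substitutions.
- The forward reaction must acylate 6 on carbon, exchange the amine on C2 for oxygen, and let that oxygen displace an ortho fluorine.

**6 from 4 and 5.** The C–N bond of the enamine is cut, leading to arylacetaldehyde 4 and morpholine 5. The condensation only has to outrun self-condensation of 4; the conjugated E-enamine is the thermodynamic product.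

**4 from 1.** Aldehyde 4 is the reduced form of ester 3, which comes from the commercial acid 1 by esterification to 2 and acetal protection. These are functional-group changes only and no skeletal bond is formed.

## Roads not taken

**Alternative 1:** ring A built by Danheiser benzannulation.
- Cut: ring A is taken apart at C4a–C8a, C5–C6 and C8–C8a.
- Key step: heating 3-[(3-methylbut-2-en-1-yl)oxy]cyclobut-2-en-1-one A1 with the siloxyalkyne A2 should open A1 to a vinylketene. This adds to the alkyne by [2+2] cycloaddition, and four-electron ring opening and six-electron electrocyclisation then give the phenol A3.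
- Merits: ring A arrives with its three oxygens already distinct, as free hydroxyl (the future O1), silyl ether (the future 5-hydroxyl) and prenyl ether (O7). No aromatic substitution has to be regioselective. In this respect the road is better than the chosen plan, which depends on para-over-ortho selectivity in step 6.
- Weak points: A1 and A2 each need several steps, and A2 is a sensitive ynol silyl ether carrying a carbinol stereocenter that is made only to be oxidised away. After A3 there still follow desilylation, oxidation to the ketone, a one-carbon insertion to close ring C, removal of the aryl silyl ether, and the same acetal cleavage beside the prenyl ether.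
- Comparison: the step count is roughly double. The chosen plan sets against the differentiation advantage a bought ring A, fluorines in 10 that differ both electronically and sterically, and a reserve route that installs the prenyloxy group before ring closure.

**Alternative 2:** ring C closed at C4–C4a by Friedel–Crafts acylation.
- Cut: C4–C4a.
- Key step: 3-(3,5-dimethoxyphenoxy)-2-(2,4-dimethoxyphenyl)prop-2-enoic acid A4 is cyclised with P2O5 in CH3SO3H to 5,7-dimethoxy-3-(2,4-dimethoxyphenyl)chromen-4-one A5.
- Merits: this is the shortest and cheapest way to the isoflavone core. The closure is unambiguous because both positions ortho to the aryloxy oxygen are equivalent, and no organofluorine chemistry is needed. In steps to the core it is better than the chosen plan.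
- Weak points: the strongly acidic medium admits neither a prenyl ether nor acetal protection, so all four oxygens arrive as methyl ethers. The end game is exhaustive demethylation with a boron halide, then monoprenylation of a tetraphenol at O7 in competition with O4' and O2', guided only by acidity.
- Comparison: the real problem of 15, telling the oxygens apart, is moved to the last step, where material is most valuable. The chosen plan is longer to the core but places every oxygen by position, and keeps the acidity-based alkylation only as a reserve.

**Alternative 3:** aryne annulation.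
- Cut: O1–C8a and C4–C4a.
- Key step: CsF releases the aryne from 3,5-bis(benzyloxy)-2-(trimethylsilyl)phenyl trifluoromethanesulfonate A6. The enolate oxygen of methyl 2-[2,4-bis(methoxymethoxy)phenyl]-3-hydroxyprop-2-enoate A7 adds at the aryne carbon remote from the flanking benzyloxy group, and the aryl anion closes on the ester to give 5,7-bis(benzyloxy)-3-[2,4-bis(methoxymethoxy)phenyl]chromen-4-one A8.
- Merits: it is convergent and mild, and both ring-fusion bonds form in one operation. The end game would be debenzylation, alkylation of the 7-hydroxyl beside a chelated 5-hydroxyl, and acetal cleavage. That differentiates O5 from O7 by hydrogen bonding, a selectivity at least as dependable as the substitution order the chosen plan relies on.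
- Weak points: A6 takes four to five steps from a phloroglucinol derivative. The ambident enolate of A7 may attack the aryne through carbon, as β-dicarbonyl compounds usually do. Hydrogenolysis of the benzyl ethers over Pd/C endangers the C2=C3 bond. The final acetal cleavage beside the prenyl ether is the same as in the chosen plan.
- Comparison: the chosen plan sets against it a commercial acyl partner, a carbon–carbon bond formed in the natural sense of enamine reactivity, and a ring closure with no ambident choice.

Key step: step 5

## Route

Assumption: the double-bond geometry of the push–pull intermediates 8 and 9 is mobile; 8 is drawn E and 9 without assignment, and neither geometry affects the product.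

Step 1
Reactants: 1 2-(2,4-dihydroxyphenyl)acetic acid
Product: 2 methyl 2-(2,4-dihydroxyphenyl)acetate
Conditions: MeOH, H2SO4 (cat.), reflux
Reagents that add atoms: methanol, CO
Why: Fischer esterification; the large excess of methanol should favour the methyl ester over the benzofuranone that the ortho hydroxyl could form, and the phenols are untouched.

Step 2
Reactants: 2 methyl 2-(2,4-dihydroxyphenyl)acetate
Product: 3 methyl 2-[2,4-bis(methoxymethoxy)phenyl]acetate
Conditions: MOMCl, i-Pr2NEt, CH2Cl2, 0 °C → rt
Reagents that add atoms: chloromethyl methyl ether, COCCl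
Why: O-alkylation of both phenols to methoxymethyl acetals under a hindered amine base, which is too weak to enolise the ester or drive lactonisation of the ortho phenol.

Step 3
Reactants: 3 methyl 2-[2,4-bis(methoxymethoxy)phenyl]acetate
Product: 4 2-[2,4-bis(methoxymethoxy)phenyl]acetaldehyde
Conditions: i-Bu2AlH (1.1 equiv), toluene, −78 °C; MeOH, then aq. potassium sodium tartrate
Reagents that add atoms: none
Why: Partial reduction of an ester by diisobutylaluminium hydride; the aluminium hemiacetal is stable at −78 °C and releases the aldehyde only on work-up, and the acetals are inert to hydride; the aldehyde is used at once.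

Step 4
Reactants: 4 2-[2,4-bis(methoxymethoxy)phenyl]acetaldehyde; 5 morpholine
Product: 6 (E)-4-{2-[2,4-bis(methoxymethoxy)phenyl]ethenyl}morpholine
Conditions: 5 (1.3 equiv), 4 Å molecular sieves, toluene, 0 °C → rt; filtered, concentrated, used crude
Reagents that add atoms: none
Why: Enamine condensation of a secondary amine with an enolisable aldehyde; the double bond conjugated with ring B forms under thermodynamic control and should be E, with the aryl and amino groups trans.

Step 5
Reactants: 6 (E)-4-{2-[2,4-bis(methoxymethoxy)phenyl]ethenyl}morpholine; 7 2,4,6-trifluorobenzoyl chloride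
Product: 10 3-[2,4-bis(methoxymethoxy)phenyl]-5,7-difluoro-4H-chromen-4-one, via enaminone 8 (not isolated), via hydroxymethylene ketone 9 (not isolated)
Conditions: Et3N, toluene, 0 °C → rt; aq. AcOH–THF, rt, aqueous phase removed, organic phase dried; K2CO3, DMF, rt → 50 °C
Reagents that add atoms: water, O
Why: The enamine β-carbon (the future C3) attacks the acid chloride and Et3N removes the proton, forming C3–C4 and the push–pull enaminone 8; this is the acylation stage of the Grohe–Heitzer quinolone synthesis, whose oxygen variant (exchange of the amine for oxygen, then closure on an ortho halogen) is the closest known reaction type. N-Acylation of the tertiary enamine gives only an acylammonium ion that reverts or passes its acyl group on, so irreversible C-acylation should prevail, and 8 is too electron-poor to be acylated again. Aqueous acetic acid adds water at the aminomethylene carbon and expels morpholine, which leaves in the aqueous phase as its acetate before any base is present and so cannot attack C7 or C2 of the fluorochromone; aryl methoxymethyl acetals tolerate this weak acid. K2CO3 then forms the enolate of 9, whose formyl-derived oxygen adds to a fluorine-bearing ortho carbon and expels fluoride through a Meisenheimer intermediate, forming O1–C8a and closing the six-membered pyranone ring by intramolecular nucleophilic aromatic substitution. The site of closure is unambiguous because the two ortho fluorines are equivalent by symmetry and the para fluorine is out of intramolecular reach, and the carbon attacked is activated by the ortho ketone and the other two fluorines. Oxygen rather than carbon attack of the ambident enolate is enforced by geometry, since carbon attack would give a four-membered ring. No stereocenter is formed.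

Step 6
Reactants: 10 3-[2,4-bis(methoxymethoxy)phenyl]-5,7-difluoro-4H-chromen-4-one; 11 3-methylbut-2-en-1-ol
Product: 12 3-[2,4-bis(methoxymethoxy)phenyl]-5-fluoro-7-[(3-methylbut-2-en-1-yl)oxy]-4H-chromen-4-one
Conditions: 11 (1.2 equiv), KOtBu (1.05 equiv), DMF, −30 → 0 °C
Reagents that add atoms: none
Why: Nucleophilic aromatic substitution by potassium prenyloxide at C7, para to the C4 carbonyl; in a polar aprotic solvent the loosely paired alkoxide is not delivered to C5 by the cation and is repelled there by the peri carbonyl oxygen. The new alkoxy donor then deactivates the ring against a second substitution, and near-stoichiometric alkoxide at low temperature limits reversible addition at C2.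

Step 7
Reactants: 12 3-[2,4-bis(methoxymethoxy)phenyl]-5-fluoro-7-[(3-methylbut-2-en-1-yl)oxy]-4H-chromen-4-one
Product: 14 3-[2,4-bis(methoxymethoxy)phenyl]-5-hydroxy-7-[(3-methylbut-2-en-1-yl)oxy]-4H-chromen-4-one, via sulfonylethyl ether 13 (not isolated)
Conditions: MeSO2CH2CH2OH (1.5 equiv), NaH (2.5 equiv), DMF, 0 °C → rt; aq. NH4Cl
Reagents that add atoms: 2-(methylsulfonyl)ethanol, CS(=O)(=O)CCO
Why: Nucleophilic aromatic substitution of the carbonyl-activated C5 fluorine by the alkoxide, then E1cB loss of methyl vinyl sulfone from ether 13 to release the phenoxide; this is the established hydroxide-equivalent method for activated aryl fluorides. The chelated 5-phenoxide makes the chromone electron-rich and protects it from further attack.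

Step 8
Reactants: 14 3-[2,4-bis(methoxymethoxy)phenyl]-5-hydroxy-7-[(3-methylbut-2-en-1-yl)oxy]-4H-chromen-4-one
Product: 15 3-(2,4-dihydroxyphenyl)-5-hydroxy-7-[(3-methylbut-2-en-1-yl)oxy]-4H-chromen-4-one
Conditions: HCl (ca. 1 M), MeOH–THF, rt → 40 °C
Reagents that add atoms: none
Why: Acid-catalysed methanolysis of the two methoxymethyl acetals; acetal exchange should be much faster than ionisation of the prenyl ether, whose oxygen sits on the electron-poor chromone ring and is only weakly basic.

## Compound list

1 | 2-(2,4-dihydroxyphenyl)acetic acid | OC(=O)Cc1ccc(O)cc1O | starting material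
2 | methyl 2-(2,4-dihydroxyphenyl)acetate | COC(=O)Cc1ccc(O)cc1O | intermediate
3 | methyl 2-[2,4-bis(methoxymethoxy)phenyl]acetate | COCOc1ccc(CC(=O)OC)c(OCOC)c1 | intermediate
4 | 2-[2,4-bis(methoxymethoxy)phenyl]acetaldehyde | COCOc1ccc(CC=O)c(OCOC)c1 | intermediate
5 | morpholine | C1COCCN1 | starting material
6 | (E)-4-{2-[2,4-bis(methoxymethoxy)phenyl]ethenyl}morpholine | COCOc1ccc(/C=C/N2CCOCC2)c(OCOC)c1 | intermediate
7 | 2,4,6-trifluorobenzoyl chloride | O=C(Cl)c1c(F)cc(F)cc1F | starting material
8 | (E)-2-[2,4-bis(methoxymethoxy)phenyl]-3-(morpholin-4-yl)-1-(2,4,6-trifluorophenyl)prop-2-en-1-one (not isolated; geometry mobile) | O=C(c1c(F)cc(F)cc1F)/C(c1ccc(OCOC)cc1OCOC)=C/N1CCOCC1 | intermediate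
9 | 2-[2,4-bis(methoxymethoxy)phenyl]-3-hydroxy-1-(2,4,6-trifluorophenyl)prop-2-en-1-one (not isolated; enol form of the β-ketoaldehyde, geometry unassigned) | O=C(c1c(F)cc(F)cc1F)C(=CO)c1ccc(OCOC)cc1OCOC | intermediate
10 | 3-[2,4-bis(methoxymethoxy)phenyl]-5,7-difluoro-4H-chromen-4-one | COCOc1ccc(-c2coc3cc(F)cc(F)c3c2=O)c(OCOC)c1 | intermediate
11 | 3-methylbut-2-en-1-ol (prenol) | CC(C)=CCO | starting material
12 | 3-[2,4-bis(methoxymethoxy)phenyl]-5-fluoro-7-[(3-methylbut-2-en-1-yl)oxy]-4H-chromen-4-one | COCOc1ccc(-c2coc3cc(OCC=C(C)C)cc(F)c3c2=O)c(OCOC)c1 | intermediate
13 | 3-[2,4-bis(methoxymethoxy)phenyl]-5-[2-(methylsulfonyl)ethoxy]-7-[(3-methylbut-2-en-1-yl)oxy]-4H-chromen-4-one (not isolated) | COCOc1ccc(-c2coc3cc(OCC=C(C)C)cc(OCCS(C)(=O)=O)c3c2=O)c(OCOC)c1 | intermediate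
14 | 3-[2,4-bis(methoxymethoxy)phenyl]-5-hydroxy-7-[(3-methylbut-2-en-1-yl)oxy]-4H-chromen-4-one | COCOc1ccc(-c2coc3cc(OCC=C(C)C)cc(O)c3c2=O)c(OCOC)c1 | intermediate
15 | 3-(2,4-dihydroxyphenyl)-5-hydroxy-7-[(3-methylbut-2-en-1-yl)oxy]-4H-chromen-4-one | CC(C)=CCOc1cc(O)c2c(=O)c(-c3ccc(O)cc3O)coc2c1 | target

## Step count and risks

Total step count: 8. Longest linear sequence: 8 steps (1 to 15); compounds 5, 7 and 11 enter as bought.

**Step 5 (key step).**
- Risk: hydrolysis of the vinylogous amide may be incomplete in weak acid. Forcing it with stronger acid would begin to strip the acetals, and forcing it in base would let the liberated morpholine substitute at C7 or add at C2 of the product. Base-induced deformylation of 9 before ring closure is a lesser risk.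
- Fallback: it sets out from ester 3 and comes back at 9, and so at 10.
  - 3 is converted with MeNH(OMe)·HCl and i-PrMgCl into the Weinreb amide 2-[2,4-bis(methoxymethoxy)phenyl]-N-methoxy-N-methylacetamide F1.
  - 2,4,6-Trifluorophenyllithium (from 1,3,5-trifluorobenzene and n-BuLi, THF, −78 °C) adds to F1 to give the deoxybenzoin 2-[2,4-bis(methoxymethoxy)phenyl]-1-(2,4,6-trifluorophenyl)ethan-1-one F2.
  - Claisen formylation of F2 with ethyl formate and NaH gives the sodium enolate of 9, which should close to 10 in the same flask. No amine is present at any point.

**Step 6.**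
- Risk: cation-assisted delivery of the alkoxide to C5 would erode the para selectivity. Over-substitution of both fluorines and alkoxide addition at C2 with opening of ring C are the other losses.
- Fallback: it sets out from enamine 6 and comes back at 12, with the 7-oxygen installed before ring closure.
  - 3,5-Difluorophenol is alkylated (prenyl bromide, K2CO3, acetone) to 1,3-difluoro-5-[(3-methylbut-2-en-1-yl)oxy]benzene F3.
  - F3 is deprotonated between the fluorines (LiN(i-Pr)2, THF, −78 °C) and carboxylated with CO2 to 2,6-difluoro-4-[(3-methylbut-2-en-1-yl)oxy]benzoic acid F4.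
  - 1-Chloro-N,N,2-trimethylprop-1-en-1-amine turns F4 under neutral conditions into 2,6-difluoro-4-[(3-methylbut-2-en-1-yl)oxy]benzoyl chloride F5.
  - Under the conditions of step 5, 6 and F5 should give (E)-2-[2,4-bis(methoxymethoxy)phenyl]-1-{2,6-difluoro-4-[(3-methylbut-2-en-1-yl)oxy]phenyl}-3-(morpholin-4-yl)prop-2-en-1-one F6, then 2-[2,4-bis(methoxymethoxy)phenyl]-1-{2,6-difluoro-4-[(3-methylbut-2-en-1-yl)oxy]phenyl}-3-hydroxyprop-2-en-1-one F7, which closes to 12. The two ortho fluorines of F5 are still equivalent, so the closure remains unambiguous.

**Step 7.**
- Risk: displacement at the peri position may be slow once the 7-alkoxy group has weakened the activation by the carbonyl. The excess alkoxide and hydride could meanwhile add at C2 and cleave ring C.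
- Fallback: it sets out from 12 and comes back at 14, separating substitution from unmasking.
  - NaOCH2CH2SiMe3 (1.1 equiv, THF–DMF, −20 °C) gives 3-[2,4-bis(methoxymethoxy)phenyl]-7-[(3-methylbut-2-en-1-yl)oxy]-5-[2-(trimethylsilyl)ethoxy]-4H-chromen-4-one F8, which is isolated.
  - Bu4NF in THF then fragments the silylethyl ether to 14 without any excess strong base.

**Step 8.**
- Risk: acid-induced ionisation of the prenyl ether during acetal cleavage would lose the prenyl group. The first adjustment is the non-protic cleavage of aryl methoxymethyl ethers with Me3SiOTf and 2,2'-bipyridyl.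
- Fallback: it sets out from 14 and comes back at 15.
  - Hot methanolic HCl strips both acetals and the prenyl group to give 3-(2,4-dihydroxyphenyl)-5,7-dihydroxy-4H-chromen-4-one F9.
  - Prenyl bromide (1.0 equiv) with K2CO3 (1.0 equiv) in acetone at rt should then alkylate the most acidic hydroxyl, the 7-hydroxyl para to the carbonyl. The bis-ether by-products would have to be removed by chromatography.

**Step 3.**
- Risk: over-reduction to the alcohol, and self-condensation of the arylacetaldehyde during work-up.
- Fallback: it sets out from 3 and comes back at 4. LiAlH4 (THF, 0 °C) reduces 3 fully to 2-[2,4-bis(methoxymethoxy)phenyl]ethan-1-ol F10, and Dess–Martin periodinane buffered with NaHCO3 in CH2Cl2 oxidises F10 to 4.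

## Further compounds

F1 | step 5 | 2-[2,4-bis(methoxymethoxy)phenyl]-N-methoxy-N-methylacetamide | CON(C)C(=O)Cc1ccc(OCOC)cc1OCOC
F2 | step 5 | 2-[2,4-bis(methoxymethoxy)phenyl]-1-(2,4,6-trifluorophenyl)ethan-1-one | O=C(Cc1ccc(OCOC)cc1OCOC)c1c(F)cc(F)cc1F
F3 | step 6 | 1,3-difluoro-5-[(3-methylbut-2-en-1-yl)oxy]benzene | CC(C)=CCOc1cc(F)cc(F)c1
F4 | step 6 | 2,6-difluoro-4-[(3-methylbut-2-en-1-yl)oxy]benzoic acid | CC(C)=CCOc1cc(F)c(C(=O)O)c(F)c1
F5 | step 6 | 2,6-difluoro-4-[(3-methylbut-2-en-1-yl)oxy]benzoyl chloride | CC(C)=CCOc1cc(F)c(C(=O)Cl)c(F)c1
F6 | step 6 | (E)-2-[2,4-bis(methoxymethoxy)phenyl]-1-{2,6-difluoro-4-[(3-methylbut-2-en-1-yl)oxy]phenyl}-3-(morpholin-4-yl)prop-2-en-1-one | O=C(c1c(F)cc(OCC=C(C)C)cc1F)/C(c1ccc(OCOC)cc1OCOC)=C/N1CCOCC1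
F7 | step 6 | 2-[2,4-bis(methoxymethoxy)phenyl]-1-{2,6-difluoro-4-[(3-methylbut-2-en-1-yl)oxy]phenyl}-3-hydroxyprop-2-en-1-one | O=C(c1c(F)cc(OCC=C(C)C)cc1F)C(=CO)c1ccc(OCOC)cc1OCOC
F8 | step 7 | 3-[2,4-bis(methoxymethoxy)phenyl]-7-[(3-methylbut-2-en-1-yl)oxy]-5-[2-(trimethylsilyl)ethoxy]-4H-chromen-4-one | COCOc1ccc(-c2coc3cc(OCC=C(C)C)cc(OCC[Si](C)(C)C)c3c2=O)c(OCOC)c1
F9 | step 8 | 3-(2,4-dihydroxyphenyl)-5,7-dihydroxy-4H-chromen-4-one | Oc1ccc(-c2coc3cc(O)cc(O)c3c2=O)c(O)c1
F10 | step 3 | 2-[2,4-bis(methoxymethoxy)phenyl]ethan-1-ol | COCOc1ccc(CCO)c(OCOC)c1
A1 | alternative 1 | 3-[(3-methylbut-2-en-1-yl)oxy]cyclobut-2-en-1-one | CC(C)=CCOC1=CC(=O)C1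
A2 | alternative 1 | racemic triethyl({1-[2,4-bis(methoxymethoxy)phenyl]-4-[(triisopropylsilyl)oxy]but-3-yn-2-yl}oxy)silane | COCOc1ccc(CC(O[Si](CC)(CC)CC)C#CO[Si](C(C)C)(C(C)C)C(C)C)c(OCOC)c1
A3 | alternative 1 | racemic 2-{2-[2,4-bis(methoxymethoxy)phenyl]-1-(triethylsilyloxy)ethyl}-5-(3-methylbut-2-enyloxy)-3-(triisopropylsilyloxy)phenol | CC(C)=CCOc1cc(O)c(C(Cc2ccc(OCOC)cc2OCOC)O[Si](CC)(CC)CC)c(O[Si](C(C)C)(C(C)C)C(C)C)c1
A4 | alternative 2 | 3-(3,5-dimethoxyphenoxy)-2-(2,4-dimethoxyphenyl)prop-2-enoic acid | COc1cc(OC)cc(OC=C(C(=O)O)c2ccc(OC)cc2OC)c1
A5 | alternative 2 | 5,7-dimethoxy-3-(2,4-dimethoxyphenyl)chromen-4-one | COc1ccc(-c2coc3cc(OC)cc(OC)c3c2=O)c(OC)c1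
A6 | alternative 3 | 3,5-bis(benzyloxy)-2-(trimethylsilyl)phenyl trifluoromethanesulfonate | C[Si](C)(C)c1c(OCc2ccccc2)cc(OCc2ccccc2)cc1OS(=O)(=O)C(F)(F)F
A7 | alternative 3 | methyl 2-[2,4-bis(methoxymethoxy)phenyl]-3-hydroxyprop-2-enoate | COC(=O)C(=CO)c1ccc(OCOC)cc1OCOC
A8 | alternative 3 | 5,7-bis(benzyloxy)-3-[2,4-bis(methoxymethoxy)phenyl]chromen-4-one | COCOc1ccc(-c2coc3cc(OCc4ccccc4)cc(OCc4ccccc4)c3c2=O)c(OCOC)c1
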